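**Retrosynthetic overview**

1. Ring E (pendant cis-lactone) is made last: transfer hydrogenation and lactonisation of a γ-keto acid, which comes from Friedel–Crafts acylation of the free pyrrole α-CH with (R)-methylsuccinic anhydride.
2. The ring-A alkene comes from a ring-A ketone through its enol triflate (Pd/formate reduction).
3. Rings C and D close together by intramolecular Friedel–Crafts–Michael addition of the pyrrole β-carbon to a butenolide. The butenolide and both adjacent stereocentres are installed by a catalytic asymmetric vinylogous Michael addition to an exocyclic enone.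
4. Ring A (azepinone) comes from one-carbon ring expansion of 6,7-dihydroindolizin-8(5H)-one (diazo insertion with 1,2-shift of the pyrrol-2-yl carbon). This moves C=O one position away from the pyrrole and turns the CH2 between them into the handle for the enone.
5. Order of ring formation: B (pyrrole, bought) → six-membered N-ring → A (by expansion) → C and D (one step) → E.

Assumption: (R)-2-methylsuccinic anhydride (17) is bought as the single enantiomer; ring letters are A = azepine, B = pyrrole, C = carbocycle, D = fused lactone, E = pendant lactone.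

**Route**

Step 1
Reactants: 1 pyrrole; 2 4-bromobutanenitrile
Product: 3 4-(1H-pyrrol-1-yl)butanenitrile
Conditions: NaH, DMF, 0 °C → rt
Reagents that add atoms: none
Why: N-alkylation (SN2) of sodium pyrrolide in a dipolar aprotic solvent goes cleanly at nitrogen; no stereocentre is formed.

Step 2
Reactants: 3 4-(1H-pyrrol-1-yl)butanenitrile
Product: 5 6,7-dihydroindolizin-8(5H)-one, via ketiminium chloride 4 (not isolated)
Conditions: HCl (g), Et2O, 0 °C → rt; then H2O, 60 °C
Reagents that add atoms: water, O
Why: Intramolecular Houben–Hoesch acylation: the nitrilium ion is attacked by the pyrrole α-carbon in a six-membered closure and the ketiminium salt is hydrolysed to the ketone.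

Step 3
Reactants: 5 6,7-dihydroindolizin-8(5H)-one
Product: 7 5,6,7,9-tetrahydro-8H-pyrrolo[1,2-a]azepin-8-one, via C-silyl ketone 6 (not isolated)
Conditions: Me3SiCHN2 (1.3 equiv), Sc(OTf)3 (20 mol %), CH2Cl2, −78 → 0 °C; then 1 M HCl, THF, rt
Reagents that add atoms: (trimethylsilyl)diazomethane, C[Si](C)(C)C=[N+]=[N-]
Why: Lewis-acid-promoted diazoalkane homologation (Tiffeneau–Demjanov-type ring expansion): the diazo carbon adds to the activated C=O and loss of N2 drives a 1,2-shift of the electron-rich pyrrol-2-yl carbon (better migrating group than CH2), giving the seven-membered ketone with C=O now β to the pyrrole; the silyl group hinders a second insertion and is removed by acid.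

Step 4
Reactants: 7 5,6,7,9-tetrahydro-8H-pyrrolo[1,2-a]azepin-8-one; 8 propanal
Product: 11 (9E)-9-propylidene-5,6,7,9-tetrahydro-8H-pyrrolo[1,2-a]azepin-8-one, via lithium aldolate 9 (not isolated), via aldol mesylate 10 (not isolated)
Conditions: LiN(SiMe3)2, THF, −78 °C; 8; then MsCl, −78 → 0 °C; then DBU, rt
Reagents that add atoms: none
Why: Directed aldol addition at the CH2 flanked by pyrrole and C=O (by far the most acidic site), then E1cB elimination of the mesylate; DBU equilibration is expected to place the ethyl group anti to the carbonyl (E).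

Step 5
Reactants: 11 (9E)-9-propylidene-5,6,7,9-tetrahydro-8H-pyrrolo[1,2-a]azepin-8-one; 12 3-methylfuran-2(5H)-one
Product: 13 9-{(1S)-1-[(2R)-4-methyl-5-oxo-2,5-dihydrofuran-2-yl]propyl}-5,6,7,9-tetrahydro-8H-pyrrolo[1,2-a]azepin-8-one (mixture of C-9 epimers)
Conditions: 12 (1.5 equiv), ProPhenol (10 mol %, as the single enantiomer that gives 13), Et2Zn (20 mol %), 4 Å MS, THF, 0 °C → rt
Reagents that add atoms: none
Why: Proposed new method: a direct catalytic asymmetric vinylogous Michael addition in which one zinc of the dinuclear zinc–ProPhenol complex deprotonates the butenolide at its γ-carbon to a zinc dienolate while the second zinc binds the s-cis enone carbonyl, so that γ-attack on the enone β-carbon inside the chiral pocket forms the C–C bond and both new stereocentres (propyl C-1 S, furanone C-2 R) and the zinc enolate is protonated by fresh butenolide; the closest known reaction type is the direct asymmetric vinylogous Michael addition of 2(5H)-furanones to nitroalkenes and chalcones, and what is new is the α-(pyrrol-2-yl) exocyclic alkylidene ketone as acceptor, used under basic bifunctional catalysis so that the free pyrrole α-CH is not engaged.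

Step 6
Reactants: 13 vinylogous Michael adduct
Product: 15 tetracyclic ring-A ketone (rings A–D; ethyl-CH S, lactone O–CH R, pyrrole-bound CH S, methyl-CH R; CH between pyrrole and C=O as epimer mixture), via endo-methyl epimer 14 (not isolated)
Conditions: Sc(OTf)3 (20 mol %), MeCN (0.01 M), 50 °C; then DBU (0.2 equiv), rt
Reagents that add atoms: none
Why: Intramolecular Friedel–Crafts-type conjugate (Michael) addition of the pyrrole β-carbon to the Lewis-acid-activated butenolide closes six-membered ring C; the tether from the furanone γ-carbon enforces the cis C/D fusion (pyrrole-bound CH S), and DBU epimerises the lactone α-carbon to the more stable exo methyl (R, trans to the ring-C bond).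

Step 7
Reactants: 15 tetracyclic ring-A ketone
Product: 16 ring-A enol triflate (C=C between the pyrrole-bound ring-A carbon and the triflyloxy carbon; other stereocentres as in 15)
Conditions: KN(SiMe3)2 (1.0 equiv), THF, −78 → 0 °C; then PhNTf2, −78 °C → rt
Reagents that add atoms: N-phenylbis(trifluoromethanesulfonimide), O=S(=O)(N(c1ccccc1)S(=O)(=O)C(F)(F)F)C(F)(F)F
Why: Enolate O-sulfonylation: the thermodynamic, pyrrole-conjugated enolate forms at the α-aryl C–H (several pKa units more acidic than the lactone α-H) and is trapped as the triflate, which removes the transient stereocentre and fixes the ring-A double bond regiospecifically.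

Step 8
Reactants: 16 ring-A enol triflate; 17 (R)-2-methylsuccinic anhydride
Product: 18 (2R)-2-methyl-4-oxo-4-[pyrrol-α-yl of 16]butanoic acid (enol triflate retained)
Conditions: Sc(OTf)3 (10 mol %), MeNO2, 40 °C
Reagents that add atoms: none
Why: Friedel–Crafts acylation at the only free pyrrole α-position; the anhydride opens at its less hindered CH2–C=O carbonyl, so the methyl stereocentre (R) is untouched, and the electron-poor enol triflate shields the ring-A alkene from acid.

Step 9
Reactants: 18 keto acid enol triflate
Product: 19 (2R)-2-methyl-4-oxo-4-[pyrrol-α-yl of the rings A–D core with ring-A CH=C]butanoic acid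
Conditions: Pd(OAc)2 (5 mol %), PPh3 (10 mol %), HCO2H, Et3N, DMF, 60 °C
Reagents that add atoms: none
Why: Palladium-catalysed formate reduction of an enol triflate (oxidative addition, decarboxylation of formate to a palladium hydride, reductive elimination) replaces OTf by H without moving the trisubstituted alkene or touching the ketone, acid or lactone.

Step 10
Reactants: 19 keto acid
Product: 21 target CNP0324368.1, via hydroxy acid 20 (not isolated)
Conditions: RuCl[(R,R)-TsDPEN](p-cymene) (2 mol %), HCO2Na, H2O/MeOH, 40 °C; then pH 6 extraction, EDC·HCl, DMAP (cat.), CH2Cl2, 0 °C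
Reagents that add atoms: none
Why: Noyori asymmetric transfer hydrogenation of the pyrrol-2-yl ketone under non-acidic conditions sets the carbinol centre R by catalyst control (the (R,R)-ligand gives R, as with aryl alkyl ketones), and carbodiimide lactonisation forms the acyl–O bond with retention at the carbinol carbon, avoiding SN1 ionisation next to the pyrrole and giving the cis-(R,R) lactone E.

**Compound list**

1 | pyrrole | c1cc[nH]c1 | starting material
2 | 4-bromobutanenitrile | N#CCCCBr | starting material
3 | 4-(1H-pyrrol-1-yl)butanenitrile | N#CCCCn1cccc1 | intermediate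
4 | 6,7-dihydroindolizin-8(5H)-iminium chloride (not isolated) | [NH2+]=C1CCCn2cccc12.[Cl-] | intermediate
5 | 6,7-dihydroindolizin-8(5H)-one | O=C1CCCn2cccc12 | intermediate
6 | 9-(trimethylsilyl)-5,6,7,9-tetrahydro-8H-pyrrolo[1,2-a]azepin-8-one (not isolated) | C[Si](C)(C)C1C(=O)CCCn2cccc12 | intermediate
7 | 5,6,7,9-tetrahydro-8H-pyrrolo[1,2-a]azepin-8-one | O=C1CCCn2cccc2C1 | intermediate
8 | propanal | CCC=O | starting material
9 | lithium aldolate of 9-(1-hydroxypropyl)-5,6,7,9-tetrahydro-8H-pyrrolo[1,2-a]azepin-8-one (not isolated) | [Li+].CCC([O-])C1C(=O)CCCn2cccc12 | intermediate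
10 | 1-(8-oxo-5,6,7,9-tetrahydro-8H-pyrrolo[1,2-a]azepin-9-yl)propyl methanesulfonate (not isolated) | CCC(OS(C)(=O)=O)C1C(=O)CCCn2cccc12 | intermediate
11 | (9E)-9-propylidene-5,6,7,9-tetrahydro-8H-pyrrolo[1,2-a]azepin-8-one | CC/C=C1/C(=O)CCCn2cccc12 | intermediate
12 | 3-methylfuran-2(5H)-one | CC1=CCOC1=O | starting material
13 | 9-{(1S)-1-[(2R)-4-methyl-5-oxo-2,5-dihydrofuran-2-yl]propyl}-5,6,7,9-tetrahydro-8H-pyrrolo[1,2-a]azepin-8-one (C-9 epimers) | CC[C@H]([C@H]1OC(=O)C(C)=C1)C1C(=O)CCCn2cccc12 | intermediate
14 | endo-methyl epimer of 15 (methyl-CH S; not isolated) | CC[C@H]1C2C(=O)CCCn3ccc(c32)[C@H]2[C@@H]1OC(=O)[C@H]2C | intermediate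
15 | tetracyclic ring-A ketone, rings A–D (ethyl-CH S, O–CH R, pyrrole-bound CH S, methyl-CH R) | CC[C@H]1C2C(=O)CCCn3ccc(c32)[C@H]2[C@@H]1OC(=O)[C@@H]2C | intermediate
16 | ring-A enol triflate of 15 | CC[C@H]1C2=C(OS(=O)(=O)C(F)(F)F)CCCn3ccc(c32)[C@H]2[C@@H]1OC(=O)[C@@H]2C | intermediate
17 | (R)-2-methylsuccinic anhydride | C[C@@H]1CC(=O)OC1=O | starting material
18 | (2R)-2-methyl-4-oxo-4-(pyrrol-α-yl of 16)butanoic acid, enol triflate | CC[C@H]1C2=C(OS(=O)(=O)C(F)(F)F)CCCn3c(C(=O)C[C@@H](C)C(=O)O)cc(c32)[C@H]2[C@@H]1OC(=O)[C@@H]2C | intermediate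
19 | (2R)-2-methyl-4-oxo-4-(pyrrol-α-yl of the A–D core, ring-A CH=C)butanoic acid | CC[C@H]1C2=CCCCn3c(C(=O)C[C@@H](C)C(=O)O)cc(c32)[C@H]2[C@@H]1OC(=O)[C@@H]2C | intermediate
20 | (2R,4R)-4-hydroxy-2-methyl-4-(pyrrol-α-yl of the A–D core)butanoic acid (not isolated) | CC[C@H]1C2=CCCCn3c([C@H](O)C[C@@H](C)C(=O)O)cc(c32)[C@H]2[C@@H]1OC(=O)[C@@H]2C | intermediate
21 | CNP0324368.1 | CC[C@H]1C2=CCCCn3c([C@H]4C[C@@H](C)C(=O)O4)cc(c32)[C@H]2[C@@H]1OC(=O)[C@@H]2C | target

**Step count and risks**

Total step count: 10. Longest linear sequence: 10 (fully linear from pyrrole).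

Steps most likely to fail:

Step 5 (proposed new method). The α-pyrrolyl group lowers the acceptor reactivity of enone 11. The level of induction with the ligand, the anti/syn ratio and the stability of the new γ-stereocentre to the basic catalyst are all unproven. The fallback uses known chemistry and sets out from 11. Compound 12 is silylated (Me3SiOTf, Et3N) to 3-methyl-2-(trimethylsilyloxy)furan F4. F4 adds to 11 under achiral Lewis acid catalysis (BF3·OEt2, CH2Cl2, −78 °C; vinylogous Mukaiyama–Michael) to give the racemic trimethylsilyl enol ether of the adduct F5, which is hydrolysed on work-up. The diastereomer with the relative configuration of 13 is separated on silica and resolved on a chiral stationary phase into 13 and its enantiomer F6. The route is rejoined at 13.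

Step 3. The vinylogous-amide carbonyl of 5 may be too unreactive, CH2 migration would give the isomeric 9-ketone, and the more electrophilic product could be homologated again. The fallback sets out from 1 and avoids the homologation. Potassium pyrrolide (KOt-Bu) opens γ-butyrolactone at 110 °C to give 4-(1H-pyrrol-1-yl)butanoic acid F1. Oxalyl chloride converts it to 4-(1H-pyrrol-1-yl)butanoyl chloride F2, and Me3SiCHN2 gives 1-diazo-5-(1H-pyrrol-1-yl)pentan-2-one F3. Rh2(OAc)4 in CH2Cl2 then effects intramolecular carbenoid substitution at the pyrrole α-carbon to give 7, where the route is rejoined.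

Step 6. The free pyrrole α-CH of 13 can attack the butenolide of another molecule, and the ketone may undergo a retro-Michael reaction under Lewis acid. The fallback sets out from 13 and acylates first. Compound 13 is acylated with 17 (Sc(OTf)3, MeNO2) at the free α-position to give the acylated adduct keto acid F7. As a 2-acylpyrrole, F7 can only react at the ring position needed for ring C and no longer oligomerises. Ring closure is forced with TfOH in CH2Cl2 and passes through the endo-methyl diketo acid F8, which DBU equilibrates to the exo-methyl tetracyclic diketo acid F9. KN(SiMe3)2 (2.1 equiv) and PhNTf2 then give 18, where the route is rejoined.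

**Further compounds**

F1 | step 3 | 4-(1H-pyrrol-1-yl)butanoic acid | OC(=O)CCCn1cccc1
F2 | step 3 | 4-(1H-pyrrol-1-yl)butanoyl chloride | ClC(=O)CCCn1cccc1
F3 | step 3 | 1-diazo-5-(1H-pyrrol-1-yl)pentan-2-one | [N-]=[N+]=CC(=O)CCCn1cccc1
F4 | step 5 | 3-methyl-2-(trimethylsilyloxy)furan | Cc1ccoc1O[Si](C)(C)C
F5 | step 5 | trimethylsilyl enol ether of the vinylogous Mukaiyama–Michael adduct (racemic, one enantiomer drawn) | CC[C@H]([C@H]1OC(=O)C(C)=C1)C1=C(O[Si](C)(C)C)CCCn2cccc12
F6 | step 5 | enantiomer of 13, 9-{(1R)-1-[(2S)-4-methyl-5-oxo-2,5-dihydrofuran-2-yl]propyl}-5,6,7,9-tetrahydro-8H-pyrrolo[1,2-a]azepin-8-one | CC[C@@H]([C@@H]1OC(=O)C(C)=C1)C1C(=O)CCCn2cccc12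
F7 | step 6 | (2R)-2-methyl-4-oxo-4-(pyrrol-α-yl of adduct 13)butanoic acid | CC[C@H]([C@H]1OC(=O)C(C)=C1)C1C(=O)CCCn2c(C(=O)C[C@@H](C)C(=O)O)ccc12
F8 | step 6 | endo-methyl epimer of F9 | CC[C@H]1C2C(=O)CCCn3c(C(=O)C[C@@H](C)C(=O)O)cc(c32)[C@H]2[C@@H]1OC(=O)[C@H]2C
F9 | step 6 | (2R)-2-methyl-4-oxo-4-(pyrrol-α-yl of ring-A ketone 15)butanoic acid | CC[C@H]1C2C(=O)CCCn3c(C(=O)C[C@@H](C)C(=O)O)cc(c32)[C@H]2[C@@H]1OC(=O)[C@@H]2C
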